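## Structural features

Compound 18 is a flavone: a 4H-chromen-4-one in which ring A and the pyranone ring C share the C4a–C8a bond, with ring B attached at C2 through the C2–C1' bond. Ring A is of the phloroglucinol type, with hydroxyl groups at C5 and C7 and a 3-methylbut-2-enyl (prenyl) chain at C8. Ring B is of the resorcinol type, with hydroxyl groups at C2' and C4' and a 2-methylbut-3-en-2-yl (1,1-dimethylallyl) group at C5', whose quaternary carbon is bound directly to the ring. The molecule has no stereocentre, so no stereocentres stand next to each other; the only stereochemical element on the way is the geometry of the enol ether double bond that becomes C2=C3. The fragile groups are the prenyl alkene beside the C7 hydroxyl and the terminal alkene beside the C4' hydroxyl, which cyclise to a chroman or a dihydrobenzofuran under protic or Lewis acid and do not survive hydrogenation or quinone oxidants. The 5-hydroxyflavone core can also undergo Wessely–Moser isomerisation (C8 to C6 substitution) under forcing acid. The real difficulty is regiochemical: the prenyl chain must sit at C8 and not C6, the quaternary carbon at C5' and not C3', and four phenols must be masked by groups that come off without acid. The key step uses C4a of ring A, which is ortho to O1, ortho to the C5 oxygen and para to the C7 oxygen; the other position ortho to O1 is C8 and already carries the prenyl chain, so an acyl carbon tethered through O1–C2=C3 can only bond to C4a.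

## Logic of the disconnections

**18 from 17.** The four O–CH2 bonds of the allyl ethers are cut. The last step must be neutral because of the two acid-sensitive alkenes and the 5-hydroxyflavone, and allyl ethers are cleaved by zerovalent palladium and an amine without acid, base or hydrogen. The gain is that every earlier intermediate is a non-chelating, non-acidic polyether. The demand is that the catalyst ionises only the aryl allyl ethers; the prenyl and 1,1-dimethylallyl groups carry no leaving group and should be inert.

**17 from 15 through 16.** The C4–C4a bond is cut, which opens ring C to a 3-aryloxy-3-arylacrylic acid. The cut is placed here because C4a is the most nucleophilic carbon of ring A and the only free position ortho to O1. The gain is one ring and the division of the molecule into an aryl ether and a carboxyl group. The demand is that the carboxyl group be cis to the aryloxy group (Z) and that the activation spare three kinds of alkene.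

**15 from 14.** The acid is traced back to its methyl ester. The ester activates the alkyne for conjugate addition one step earlier; the free acid is needed only for the acylation. The demand is that hydroxide attack the ester carbonyl and not the enol ether carbon.

**14 from 4 and 13.** The O1–C2 bond is cut as a conjugate addition of a phenol to an arylpropiolate. This is the convergent step and splits the skeleton into ring A and ring B halves of similar size. The demand is O-attack rather than C-attack of the phloroglucinol-type phenoxide, and anti addition so that ester and aryloxy group end up cis.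

**13 from 10 through 11 and 12.** The bond between the alkyne and the ester carbon is cut, and the alkyne is traced to the formyl carbon by a one-carbon homologation. The aldehyde is the function ring B starts with, so no extra carbon–carbon coupling to the ring is needed. The demand is that the organolithium stage be run cold enough to leave the aryl allyl ethers alone.

**10 from 9, 9 from 6 through 7 and 8, 6 from 5 and 3.** The two O-allyl bonds are cut first, then the bond from C5' to the quaternary carbon, which is made by a [3,3] shift from the C4' oxygen, then the O–prenyl bond. The Claisen rearrangement builds the reversed prenyl group with the correct connectivity from a cheap prenyl ether. The demands are two: the chelated C2' hydroxyl must be masked in the flask (as in 7), otherwise migration goes to C3'; and the allyl ethers must be introduced only after this step, because an aryl allyl ether would rearrange under the same conditions.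

**4 from 2 and 3, 2 from 1.** The C8–CH2 bond is cut as an ortho C-alkylation of a phenoxide, and the two O-allyl bonds as a double etherification. Both positions ortho to the hydroxyl of 2 are equivalent, so ortho attack gives one constitution. The demands are ortho- over para- and O-selectivity in the prenylation and acceptance of a statistical diallylation of a symmetric triol.

## Other disconnections considered

**Alternative 1:** The cut is the C2–C1' bond, with a temporary ester bridge from a C3 carboxyl group to the C2' oxygen. In the forward direction the ortho-bromoaryl chromone-3-carboxylate A2 would be treated with Pd(OAc)2 and PCy3. Zerovalent palladium formed in the flask inserts into the C–Br bond, the chromone C2–H bond is palladated intramolecularly, and reductive elimination gives the lactone-bridged flavone A1.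

- In its favour: the tether fixes the site of arylation, the C2' oxygen is automatically ortho to the new bond, the two halves are joined by a simple esterification, and ring C already exists, so no alkene geometry has to be controlled.
- Against it here: the bridge must be removed again (lactone opening under base, to which the pyranone ring is itself sensitive, then loss of the carboxyl group), and the three methoxymethyl ethers must be cleaved with acid next to both sensitive alkenes. The arylpalladium intermediate meets two alkenes at the temperature such arylations need. A2 requires a brominated ring B phenol that still needs the Claisen chemistry of the chosen plan, and a prenylated chromone-3-carboxylic acid.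
- Comparison: on structure the two plans are equal in convergence. On mechanism the alternative is the better in that its bond-forming step is catalytic, needs no electrophilic acyl species and has no Z/E requirement, but it gives this back in the acidic deprotection. On step economy it is the weaker, with at least three operations between A1 and 18 against one between 17 and 18.

**Alternative 2:** The cut removes two bonds of ring B, C1'–C2' and C5'–C6', so that ring B is built by cycloaddition. In the forward direction the bis-silyloxy diene A5, which carries the 1,1-dimethylallyl group at its C4 terminus, would add to the 2-ethynylchromone A4. Loss of methanol and of the silyl groups would aromatise the adduct to the resorcinol ring of A3.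

- In its favour: the constitution of the diene fixes the positions of both ring B oxygens and of the quaternary substituent, so no Claisen regiochemistry arises; ring B emerges with free hydroxyls, so only two protecting groups remain.
- Against it here: the reacting diene terminus bears a tertiary alkyl group, which slows the cycloaddition. The alkyne of A4 is activated only through the pyranone double bond, which is itself a competing dienophile and Michael acceptor for a silyl ketene acetal. A4 and A5 each need several steps, and the remaining methoxymethyl ethers again need acid.
- Comparison: on structure the alternative is the better at C5', where the chosen plan depends on the direction of a sigmatropic shift, and it carries fewer protecting groups. On mechanism the chosen plan is on firmer ground, since an intramolecular acylation of a trioxygenated ring is more predictable than an intermolecular Diels–Alder reaction of a hindered diene with a weak dienophile. On step economy the two are about equal up to the key step, and the alternative loses through its acidic last step.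

**Alternative 3:** The cut is the O1–C8a bond. In the forward direction the bromoaryl 1,3-diketone A7 would be treated with CuI, 1,10-phenanthroline and K2CO3, and the enol oxygen remote from ring A would displace bromide to close ring C and give the tetra-O-methoxymethyl flavone A6.

- In its favour: the diketone comes from a Claisen-type condensation of two aryl carbonyl compounds; the ring closure does not depend on an alkene geometry, since the enol forms interconvert; the basic medium leaves the alkenes alone; and the halide fixes the position of ring closure.
- Against it here: A7 needs a ring A that carries acyl, bromine, prenyl and two ether groups, with the bromine between the acyl and prenyl groups, which is hard to reach regioselectively from phloroglucinol. The C–Br bond is flanked on both sides and sits on an electron-rich ring, which slows copper insertion. The four methoxymethyl ethers need acid for removal.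
- Comparison: on mechanism the alternative is the equal of the chosen plan, and the better in that no alkene geometry and no acyl electrophile are involved. On structure the chosen plan is the better, because it uses the C–H bond at C4a directly and needs no halogen on ring A. On step economy the chosen plan is shorter by the steps needed to place that halogen, and its last step is neutral.

Key step: step 10

Remark on the chemistry: closure at C4–C4a needs the carboxyl group and the aryloxy group on the same side of the double bond. With oxygen ranking above carbon at C3 and the carboxyl group above hydrogen at C2, this is the Z acid, which is what anti addition delivers. Common reagents (allyl bromide, N,O-bis(trimethylsilyl)acetamide, 2,6-di-tert-butyl-4-methylpyridine) are taken as commercial.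

## Route

Step 1
Reactants: 1 phloroglucinol (benzene-1,3,5-triol)
Product: 2 3,5-bis(allyloxy)phenol
Conditions: allyl bromide (2.0 equiv), K2CO3 (2.2 equiv), DMF, 0 °C to rt; chromatographic separation from mono- and tri-ether
Reagents that add atoms: allyl bromide, C=CCBr
Why: Williamson O-alkylation in a dipolar aprotic solvent, which favours O- over C-allylation; the three hydroxyls are equivalent, so the stoichiometry steers the statistical mixture towards the diether and no regiochemical question arises.

Step 2
Reactants: 2 3,5-bis(allyloxy)phenol; 3 1-bromo-3-methylbut-2-ene (prenyl bromide)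
Product: 4 3,5-bis(allyloxy)-2-(3-methylbut-2-en-1-yl)phenol
Conditions: NaH (1.0 equiv), toluene, 0 °C; then 3 (1.0 equiv), 0 °C to rt
Reagents that add atoms: none
Why: Ortho-selective C-alkylation of a sodium phenoxide held as a contact ion pair in a non-polar solvent; the two positions ortho to the hydroxyl are equivalent and each is also activated by an allyloxy group, so ortho attack should give a single constitution, while the tight sodium–oxygen pairing disfavours O-alkylation and attack at the position between the two ethers.

Step 3
Reactants: 5 2,4-dihydroxybenzaldehyde; 3 1-bromo-3-methylbut-2-ene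
Product: 6 2-hydroxy-4-[(3-methylbut-2-en-1-yl)oxy]benzaldehyde
Conditions: 3 (1.05 equiv), KHCO3 (1.5 equiv), MeCN, 60 °C
Reagents that add atoms: none
Why: Regioselective Williamson etherification; the 4-hydroxyl, para to the formyl group, is the more acidic, while the 2-hydroxyl is tied up in a hydrogen bond to the formyl oxygen and should not be deprotonated by hydrogen carbonate.

Step 4
Reactants: 6 2-hydroxy-4-[(3-methylbut-2-en-1-yl)oxy]benzaldehyde
Product: 9 2,4-dihydroxy-5-(2-methylbut-3-en-2-yl)benzaldehyde, via mono-silyl ether 7 (not isolated), via bis-silyl ether 8 (not isolated)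
Conditions: N,O-bis(trimethylsilyl)acetamide (3 equiv), PhNEt2, 60 °C then 185 °C (sealed tube); then MeOH, K2CO3 (cat.), rt
Reagents that add atoms: none
Why: Aromatic Claisen rearrangement ([3,3] shift followed by enolisation of the dienone); silylation of the 2-hydroxyl removes the chelate that would direct migration to C3, so the tertiary allyl terminus should go to the unhindered C5, and silylation of the newly formed 4-hydroxyl should suppress the abnormal Claisen pathway and dihydrobenzofuran formation before methanolysis returns the diphenol.

Step 5
Reactants: 9 2,4-dihydroxy-5-(2-methylbut-3-en-2-yl)benzaldehyde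
Product: 10 2,4-bis(allyloxy)-5-(2-methylbut-3-en-2-yl)benzaldehyde
Conditions: allyl bromide (3 equiv), K2CO3 (3 equiv), DMF, 50 °C
Reagents that add atoms: allyl bromide, C=CCBr
Why: Williamson etherification of both phenols; the allyl groups are put on only after the sigmatropic step, so they cannot rearrange, and the base-stable aldehyde and terminal alkene are untouched.

Step 6
Reactants: 10 2,4-bis(allyloxy)-5-(2-methylbut-3-en-2-yl)benzaldehyde
Product: 11 1,5-bis(allyloxy)-2-(2,2-dibromoethenyl)-4-(2-methylbut-3-en-2-yl)benzene
Conditions: CBr4 (2 equiv), PPh3 (2 equiv), Zn dust (2 equiv), CH2Cl2, rt; then 10, 0 °C to rt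
Reagents that add atoms: carbon tetrabromide, BrC(Br)(Br)Br
Why: Corey–Fuchs dibromo-olefination, a Wittig reaction of the dibromomethylene ylide with the aldehyde; the medium is neutral and the isolated alkenes and allyl ethers do not react with the ylide.

Step 7
Reactants: 11 1,5-bis(allyloxy)-2-(2,2-dibromoethenyl)-4-(2-methylbut-3-en-2-yl)benzene
Product: 13 methyl 3-[2,4-bis(allyloxy)-5-(2-methylbut-3-en-2-yl)phenyl]prop-2-ynoate, via lithium acetylide 12 (not isolated)
Conditions: n-BuLi (2.1 equiv), THF, −78 °C; then ClCO2Me (1.5 equiv), −78 to 0 °C
Reagents that add atoms: methyl chloroformate, COC(=O)Cl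
Why: Second stage of the Corey–Fuchs sequence: bromine–lithium exchange, Fritsch–Buttenberg–Wiechell rearrangement and metalation give acetylide 12, which is acylated at carbon by the chloroformate; at −78 °C the aryl allyl ethers should not be deprotonated.

Step 8
Reactants: 4 3,5-bis(allyloxy)-2-(3-methylbut-2-en-1-yl)phenol; 13 methyl 3-[2,4-bis(allyloxy)-5-(2-methylbut-3-en-2-yl)phenyl]prop-2-ynoate
Product: 14 methyl (2Z)-3-[3,5-bis(allyloxy)-2-(3-methylbut-2-en-1-yl)phenoxy]-3-[2,4-bis(allyloxy)-5-(2-methylbut-3-en-2-yl)phenyl]prop-2-enoate
Conditions: Cs2CO3 (0.3 equiv), DMF, rt to 50 °C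
Reagents that add atoms: none
Why: Base-catalysed oxa-Michael addition of the phenoxide to C3 of the ynoate; the allenoate is protonated by a further molecule of 4 on the side away from the new C–O bond (anti addition), which places ester and aryloxy group cis (Z), and the mild temperature with substoichiometric base is meant to keep this kinetic geometry.

Step 9
Reactants: 14 methyl (2Z)-3-[3,5-bis(allyloxy)-2-(3-methylbut-2-en-1-yl)phenoxy]-3-[2,4-bis(allyloxy)-5-(2-methylbut-3-en-2-yl)phenyl]prop-2-enoate
Product: 15 (2Z)-3-[3,5-bis(allyloxy)-2-(3-methylbut-2-en-1-yl)phenoxy]-3-[2,4-bis(allyloxy)-5-(2-methylbut-3-en-2-yl)phenyl]prop-2-enoic acid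
Conditions: LiOH·H2O (5 equiv), THF/MeOH/H2O, rt to 40 °C; then 0.5 M HCl, 0 °C, to pH 3
Reagents that add atoms: lithium hydroxide, [Li+].[OH-]
Why: Saponification by acyl–oxygen cleavage; C3 is fully substituted and shielded by two aryl groups, so hydroxide should attack the ester carbonyl and not displace the aryloxide, and the alkenes and allyl ethers are inert to base and to brief cold dilute acid.

Step 10
Reactants: 15 (2Z)-3-[3,5-bis(allyloxy)-2-(3-methylbut-2-en-1-yl)phenoxy]-3-[2,4-bis(allyloxy)-5-(2-methylbut-3-en-2-yl)phenyl]prop-2-enoic acid
Product: 17 5,7-bis(allyloxy)-2-[2,4-bis(allyloxy)-5-(2-methylbut-3-en-2-yl)phenyl]-8-(3-methylbut-2-en-1-yl)-4H-chromen-4-one, via mixed trifluoroacetic anhydride 16 (not isolated)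
Conditions: (CF3CO)2O (1.5 equiv), 2,6-di-tert-butyl-4-methylpyridine (3 equiv), CH2Cl2, 0 °C to rt
Reagents that add atoms: none
Why: Trifluoroacetic anhydride converts the acid into mixed anhydride 16, and the hindered pyridine, which cannot be acylated, takes up the trifluoroacetic acid. The acyl carbon of 16 is attacked by C4a of the aryloxy ring, the carbon ortho to O1 and to the C5 allyloxy group and para to the C7 allyloxy group; the arenium ion then gives its proton to the base and the ring is aromatic again. The closest known reaction type is the intramolecular Friedel–Crafts acylation of 3-aryloxycinnamic acids to flavones, run here with the mixed-anhydride activation used for acylating phenol ethers. Ring C closes in a 6-exo-trig mode, C4a adding to the trigonal acyl carbon whose C=O bond stays outside the new ring. No stereocentre is formed; the Z double bond of 15 becomes C2=C3 of the pyranone. Site selectivity is secured because the only other position ortho to O1 carries the prenyl chain, the position between the two allyloxy groups cannot reach the acyl carbon, and ring B stands trans to the carboxyl group. Chemoselectivity rests on the buffered, non-protic medium and the low temperature, under which the prenyl and 1,1-dimethylallyl alkenes, the enol ether and the allyl ethers should be neither protonated nor rearranged.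

Step 11
Reactants: 17 5,7-bis(allyloxy)-2-[2,4-bis(allyloxy)-5-(2-methylbut-3-en-2-yl)phenyl]-8-(3-methylbut-2-en-1-yl)-4H-chromen-4-one
Product: 18 5,7-dihydroxy-2-[2,4-dihydroxy-5-(2-methylbut-3-en-2-yl)phenyl]-8-(3-methylbut-2-en-1-yl)-4H-chromen-4-one
Conditions: Pd(PPh3)4 (10 mol%), morpholine (12 equiv), THF, rt, argon
Reagents that add atoms: none
Why: Tsuji–Trost-type deallylation: zerovalent palladium ionises each aryl allyl ether to a π-allyl complex and a phenoxide and morpholine captures the allyl group; the prenyl and 1,1-dimethylallyl groups have no allylic leaving group and the medium is never acidic, so chroman formation and Wessely–Moser isomerisation should not arise.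

## Compound list

1 | phloroglucinol (benzene-1,3,5-triol) | Oc1cc(O)cc(O)c1 | starting material
2 | 3,5-bis(allyloxy)phenol | Oc1cc(OCC=C)cc(OCC=C)c1 | intermediate
3 | 1-bromo-3-methylbut-2-ene (prenyl bromide) | CC(C)=CCBr | starting material
4 | 3,5-bis(allyloxy)-2-(3-methylbut-2-en-1-yl)phenol | Oc1cc(OCC=C)cc(OCC=C)c1CC=C(C)C | intermediate
5 | 2,4-dihydroxybenzaldehyde | O=Cc1ccc(O)cc1O | starting material
6 | 2-hydroxy-4-[(3-methylbut-2-en-1-yl)oxy]benzaldehyde | O=Cc1ccc(OCC=C(C)C)cc1O | intermediate
7 | 4-[(3-methylbut-2-en-1-yl)oxy]-2-(trimethylsilyloxy)benzaldehyde (formed in the flask) | O=Cc1ccc(OCC=C(C)C)cc1O[Si](C)(C)C | intermediate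
8 | 5-(2-methylbut-3-en-2-yl)-2,4-bis(trimethylsilyloxy)benzaldehyde (formed in the flask) | O=Cc1cc(C(C)(C)C=C)c(O[Si](C)(C)C)cc1O[Si](C)(C)C | intermediate
9 | 2,4-dihydroxy-5-(2-methylbut-3-en-2-yl)benzaldehyde | O=Cc1cc(C(C)(C)C=C)c(O)cc1O | intermediate
10 | 2,4-bis(allyloxy)-5-(2-methylbut-3-en-2-yl)benzaldehyde | O=Cc1cc(C(C)(C)C=C)c(OCC=C)cc1OCC=C | intermediate
11 | 1,5-bis(allyloxy)-2-(2,2-dibromoethenyl)-4-(2-methylbut-3-en-2-yl)benzene | BrC(Br)=Cc1cc(C(C)(C)C=C)c(OCC=C)cc1OCC=C | intermediate
12 | lithium [2,4-bis(allyloxy)-5-(2-methylbut-3-en-2-yl)phenyl]acetylide (formed in the flask) | [Li]C#Cc1cc(C(C)(C)C=C)c(OCC=C)cc1OCC=C | intermediate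
13 | methyl 3-[2,4-bis(allyloxy)-5-(2-methylbut-3-en-2-yl)phenyl]prop-2-ynoate | COC(=O)C#Cc1cc(C(C)(C)C=C)c(OCC=C)cc1OCC=C | intermediate
14 | methyl (2Z)-3-[3,5-bis(allyloxy)-2-(3-methylbut-2-en-1-yl)phenoxy]-3-[2,4-bis(allyloxy)-5-(2-methylbut-3-en-2-yl)phenyl]prop-2-enoate | COC(=O)/C=C(\Oc1cc(OCC=C)cc(OCC=C)c1CC=C(C)C)c1cc(C(C)(C)C=C)c(OCC=C)cc1OCC=C | intermediate
15 | (2Z)-3-[3,5-bis(allyloxy)-2-(3-methylbut-2-en-1-yl)phenoxy]-3-[2,4-bis(allyloxy)-5-(2-methylbut-3-en-2-yl)phenyl]prop-2-enoic acid | OC(=O)/C=C(\Oc1cc(OCC=C)cc(OCC=C)c1CC=C(C)C)c1cc(C(C)(C)C=C)c(OCC=C)cc1OCC=C | intermediate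
16 | mixed anhydride of acid 15 with trifluoroacetic acid, Z (formed in the flask) | O=C(OC(=O)C(F)(F)F)/C=C(\Oc1cc(OCC=C)cc(OCC=C)c1CC=C(C)C)c1cc(C(C)(C)C=C)c(OCC=C)cc1OCC=C | intermediate
17 | 5,7-bis(allyloxy)-2-[2,4-bis(allyloxy)-5-(2-methylbut-3-en-2-yl)phenyl]-8-(3-methylbut-2-en-1-yl)-4H-chromen-4-one | C=CC(C)(C)c1cc(-c2cc(=O)c3c(OCC=C)cc(OCC=C)c(CC=C(C)C)c3o2)c(OCC=C)cc1OCC=C | intermediate
18 | 5,7-dihydroxy-2-[2,4-dihydroxy-5-(2-methylbut-3-en-2-yl)phenyl]-8-(3-methylbut-2-en-1-yl)-4H-chromen-4-one | C=CC(C)(C)c1cc(-c2cc(=O)c3c(O)cc(O)c(CC=C(C)C)c3o2)c(O)cc1O | target

## Step count and least certain steps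

Total step count: 11. Longest linear sequence: 9 steps (steps 3 to 11, from 5 to 18); the ring A branch (steps 1 and 2) joins at step 8.

**Step 10 (key step).**
- What may go wrong: the buffered mixed anhydride, whose acyl group is deactivated as a vinylogous carbonate, may acylate too slowly. Trifluoroacetylation of one of the electron-rich rings, or isomerisation of the Z double bond before closure, could then compete. If the buffering fails, protonation of the prenyl alkene becomes possible.
- Fallback: abandon the acylation and close ring C at O1–C2, setting out from 4 and 11 and returning at 17. Phenol 4 would be formylated at its only free ortho position (MgCl2, Et3N, paraformaldehyde, MeCN, reflux) to give 4,6-bis(allyloxy)-2-hydroxy-3-(3-methylbut-2-en-1-yl)benzaldehyde F1. Its sodium phenoxide (NaH, THF) would be treated with lithium acetylide 12, made from 11 as in step 7, to give the racemic propargylic alcohol 1-[4,6-bis(allyloxy)-2-hydroxy-3-(3-methylbut-2-en-1-yl)phenyl]-3-[2,4-bis(allyloxy)-5-(2-methylbut-3-en-2-yl)phenyl]prop-2-yn-1-ol F2. MnO2 in CH2Cl2 would oxidise this to the ortho-hydroxyaryl ynone 1-[4,6-bis(allyloxy)-2-hydroxy-3-(3-methylbut-2-en-1-yl)phenyl]-3-[2,4-bis(allyloxy)-5-(2-methylbut-3-en-2-yl)phenyl]prop-2-yn-1-one F3. Et2NH in EtOH would then add to the ynone, and the phenol would displace the amine in a 6-endo closure to give 17.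

**Step 4.**
- What may go wrong: fragmentation of the electron-poor aryl prenyl ether (loss of the C5 unit as a diene) may compete with the [3,3] shift. Incomplete silylation would leave the chelate in place and divert migration towards C3.
- Fallback: build the quaternary carbon by cross-coupling instead, setting out from 5 and returning at 10. Bromination (NBS, MeCN, 0 °C) should give 5-bromo-2,4-dihydroxybenzaldehyde F4, and allylation (allyl bromide, K2CO3, DMF) 2,4-bis(allyloxy)-5-bromobenzaldehyde F5. A γ-selective Suzuki–Miyaura coupling with 3,3-dimethylallylboronic acid pinacol ester (Pd(OAc)2, a bulky dialkylbiarylphosphine chosen for branched selectivity, K3PO4, THF/H2O, 40 to 60 °C) would give 10. The bulky ligand and the absence of a soft nucleophile are expected to keep zerovalent palladium from ionising the aryl allyl ethers.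

**Step 8.**
- What may go wrong: addition may be slow, because the phenoxide is hindered by its ortho prenyl chain and the alkyne is deactivated by the donor-substituted ring B. Heating may then erode the Z geometry through reversible addition–elimination, and attack through a ring carbon of the phenoxide would lead towards a 4-arylcoumarin.
- Fallback: replace the addition by a stereoretentive substitution, setting out from 13 and returning at 14. Anti hydroiodination (NaI, AcOH, 70 °C) should give methyl (2Z)-3-[2,4-bis(allyloxy)-5-(2-methylbut-3-en-2-yl)phenyl]-3-iodoprop-2-enoate F6. Coupling with 4 (CuI, N,N-dimethylglycine, Cs2CO3, dioxane, 90 °C), an Ullmann-type vinylation with retention of geometry, would give 14.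

**Step 2.**
- What may go wrong: O-prenylation, attack at the position between the two allyloxy groups, and double C-alkylation may lower the amount of the ortho product and make it hard to purify.
- Fallback: reverse the order of the two alkylations, setting out from 1 and 3 and returning at 4. C-prenylation of 1 (DBU, THF, 0 °C to rt), in which all three ring carbons are equivalent, should give 2-(3-methylbut-2-en-1-yl)benzene-1,3,5-triol F7. Allylation with two equivalents of allyl bromide (K2CO3, acetone) is expected to take the unhindered hydroxyl para to the chain and one of the two hindered ones, giving 4; the isomer with both flanking hydroxyls allylated would have to be removed by chromatography.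

## Further compounds

F1 | step 10 | 4,6-bis(allyloxy)-2-hydroxy-3-(3-methylbut-2-en-1-yl)benzaldehyde | Oc1c(C=O)c(OCC=C)cc(OCC=C)c1CC=C(C)C
F2 | step 10 | 1-[4,6-bis(allyloxy)-2-hydroxy-3-(3-methylbut-2-en-1-yl)phenyl]-3-[2,4-bis(allyloxy)-5-(2-methylbut-3-en-2-yl)phenyl]prop-2-yn-1-ol (racemic) | OC(C#Cc1cc(C(C)(C)C=C)c(OCC=C)cc1OCC=C)c1c(O)c(CC=C(C)C)c(OCC=C)cc1OCC=C
F3 | step 10 | 1-[4,6-bis(allyloxy)-2-hydroxy-3-(3-methylbut-2-en-1-yl)phenyl]-3-[2,4-bis(allyloxy)-5-(2-methylbut-3-en-2-yl)phenyl]prop-2-yn-1-one | O=C(C#Cc1cc(C(C)(C)C=C)c(OCC=C)cc1OCC=C)c1c(O)c(CC=C(C)C)c(OCC=C)cc1OCC=C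
F4 | step 4 | 5-bromo-2,4-dihydroxybenzaldehyde | O=Cc1cc(Br)c(O)cc1O
F5 | step 4 | 2,4-bis(allyloxy)-5-bromobenzaldehyde | O=Cc1cc(Br)c(OCC=C)cc1OCC=C
F6 | step 8 | methyl (2Z)-3-[2,4-bis(allyloxy)-5-(2-methylbut-3-en-2-yl)phenyl]-3-iodoprop-2-enoate | COC(=O)/C=C(\I)c1cc(C(C)(C)C=C)c(OCC=C)cc1OCC=C
F7 | step 2 | 2-(3-methylbut-2-en-1-yl)benzene-1,3,5-triol | Oc1cc(O)c(CC=C(C)C)c(O)c1
A1 | alternative 1 | lactone-bridged flavone: tris(methoxymethoxy)-substituted chromeno[4,3-b]chromene-6,7-dione carrying the prenyl and 1,1-dimethylallyl groups | O=C1Oc2cc(OCOC)c(C(C)(C)C=C)cc2-c2oc3c(CC=C(C)C)c(OCOC)cc(OCOC)c3c(=O)c21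
A2 | alternative 1 | 2-bromo-5-(methoxymethoxy)-4-(2-methylbut-3-en-2-yl)phenyl 5,7-bis(methoxymethoxy)-8-(3-methylbut-2-en-1-yl)-4-oxo-4H-chromene-3-carboxylate | O=C(Oc1cc(OCOC)c(C(C)(C)C=C)cc1Br)c1coc2c(CC=C(C)C)c(OCOC)cc(OCOC)c2c1=O
A3 | alternative 2 | 2-[2,4-dihydroxy-5-(2-methylbut-3-en-2-yl)phenyl]-5,7-bis(methoxymethoxy)-8-(3-methylbut-2-en-1-yl)-4H-chromen-4-one | C=CC(C)(C)c1cc(-c2cc(=O)c3c(OCOC)cc(OCOC)c(CC=C(C)C)c3o2)c(O)cc1O
A4 | alternative 2 | 2-ethynyl-5,7-bis(methoxymethoxy)-8-(3-methylbut-2-en-1-yl)-4H-chromen-4-one | C#Cc1cc(=O)c2c(OCOC)cc(OCOC)c(CC=C(C)C)c2o1
A5 | alternative 2 | 1-methoxy-5,5-dimethyl-1,3-bis(trimethylsilyloxy)hepta-1,3,6-triene (double-bond geometry not defined) | COC(O[Si](C)(C)C)=CC(O[Si](C)(C)C)=CC(C)(C)C=C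
A6 | alternative 3 | 2-[2,4-bis(methoxymethoxy)-5-(2-methylbut-3-en-2-yl)phenyl]-5,7-bis(methoxymethoxy)-8-(3-methylbut-2-en-1-yl)-4H-chromen-4-one | C=CC(C)(C)c1cc(-c2cc(=O)c3c(OCOC)cc(OCOC)c(CC=C(C)C)c3o2)c(OCOC)cc1OCOC
A7 | alternative 3 | 1-[2-bromo-4,6-bis(methoxymethoxy)-3-(3-methylbut-2-en-1-yl)phenyl]-3-[2,4-bis(methoxymethoxy)-5-(2-methylbut-3-en-2-yl)phenyl]propane-1,3-dione | O=C(CC(=O)c1cc(C(C)(C)C=C)c(OCOC)cc1OCOC)c1c(Br)c(CC=C(C)C)c(OCOC)cc1OCOC
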